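**Retrosynthetic overview**

1. Indene locants are used for the hydrindane: C1 ethylidene, C2 OAc, C3, C3a, C4 methylene, C5 enoate, C6 OH, C7 isopropyl, C7a; ring A is the cyclopentane, ring B the cyclohexane; β is the face of H-3a, α the face of H-7a.
2. Late stage on ring B, in forward order: C7 acetyl to isopropyl (Wittig, selective hydrogenation); C4 silyl enol ether to the 5β-hydroxy C4 ketone (Rubottom); C4 ketone to methylene (Takai–Lombardo); acylation of O-5; cleavage of the PMB ether at O-6.
3. Key disconnection: rings A and B are formed together from an acyclic tetraenone by an intramolecular Diels–Alder reaction that makes the C6–C7 and C3a–C7a bonds (ring A is the three-carbon tether C1–C2–C3, ring B the cyclohexene). The dienophile is unveiled in the same flask by a Stille coupling.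
4. Enabling feature: in ring B, C4 (sp2) and C6 (C–O) stand 1,3 across C5, so C6=C5–C4=C3a maps onto a 1-alkoxy-3-silyloxy diene, while C7 (isopropyl as reduced acetyl) and C7a map onto an (E)-enone. The Z-ethylidene at C1 next to the C2 acetate supplies the allylic strain that relays the one preset stereocentre (C2) to C3a, C7a, C7 and C6.
5. The acyclic chain is built linearly from methyl 4-chloro-4-oxobutanoate, propyne (C2 set by asymmetric transfer hydrogenation), ethynylmagnesium bromide and 4-methoxybenzyl alcohol.

Key step: step 10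

Remark: the Z-configured acyl donor and the stannyl enone coupling partner are treated as not purchasable and are prepared; the sense of induction of the Ru catalyst in step 2 is the one expected from its usual model. Abbreviations: TBS = tert-butyldimethylsilyl, PMB = 4-methoxybenzyl, DMDO = dimethyldioxirane.

**Route**

Step 1
Reactants: 1 methyl 4-chloro-4-oxobutanoate; 2 propyne
Product: 3 methyl 4-oxohept-5-ynoate
Conditions: PdCl2(PPh3)2 (cat.), CuI (cat.), Et3N, THF, 0 °C to rt
Reagents that add atoms: none
Why: acyl Sonogashira coupling of an acid chloride with a terminal alkyne should give the ynone without touching the methyl ester.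

Step 2
Reactants: 3 methyl 4-oxohept-5-ynoate
Product: 5 (S)-5-(prop-1-yn-1-yl)dihydrofuran-2(3H)-one, via hydroxy ester 4 (not isolated)
Conditions: RuCl(p-cymene)[(S,S)-TsDPEN] (cat.), i-PrOH, rt; then TsOH (cat.), CH2Cl2, rt
Reagents that add atoms: none
Why: Noyori asymmetric transfer hydrogenation of the alkynyl ketone should set the carbinol stereocentre (the future C2) as S under catalyst control, the alkynyl group taking the π-position of the usual model, and the γ-hydroxy ester then lactonises.

Step 3
Reactants: 5 (S)-5-(prop-1-yn-1-yl)dihydrofuran-2(3H)-one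
Product: 6 (S)-4-hydroxy-N-methoxy-N-methylhept-5-ynamide
Conditions: MeNH(OMe)·HCl, AlMe3, CH2Cl2, 0 °C to rt
Reagents that add atoms: N,O-dimethylhydroxylamine hydrochloride, CNOC.Cl
Why: aluminium amide aminolysis of the lactone (Weinreb amide formation) should open the ring and free the propargylic hydroxyl that directs the next step; the stereocentre is not involved.

Step 4
Reactants: 6 (S)-4-hydroxy-N-methoxy-N-methylhept-5-ynamide
Product: 8 (4S,5E)-4-hydroxy-5-iodo-N-methoxy-N-methylhept-5-enamide, via vinylstannane 7 (not isolated)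
Conditions: Bu3SnH, PdCl2(PPh3)2 (cat.), THF, 0 °C; then I2, CH2Cl2, 0 °C
Reagents that add atoms: iodine, II
Why: palladium-catalysed syn-hydrostannation of a propargylic alcohol should place tin on the alkyne carbon next to the carbinol with hydrogen cis to it, and iododestannylation with retention then gives the E-iodide whose methyl group is cis to the carbinol carbon (the future Z-ethylidene).

Step 5
Reactants: 8 (4S,5E)-4-hydroxy-5-iodo-N-methoxy-N-methylhept-5-enamide; 9 ethynylmagnesium bromide
Product: 10 (6S,7E)-6-hydroxy-7-iodonon-7-en-1-yn-3-one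
Conditions: HC≡CMgBr (3 equiv), THF, 0 °C; aq. NH4Cl
Reagents that add atoms: none
Why: Weinreb ketone synthesis, in which the chelated tetrahedral intermediate should stop the addition at the ynone while the first equivalent of Grignard reagent only deprotonates the hydroxyl.

Step 6
Reactants: 10 (6S,7E)-6-hydroxy-7-iodonon-7-en-1-yn-3-one
Product: 11 (1E,6S,7E)-6-hydroxy-7-iodo-1-[(4-methoxybenzyl)oxy]nona-1,7-dien-3-one
Conditions: 4-MeOC6H4CH2OH (1.5 equiv), PMe3 (cat.), CH2Cl2, 0 °C to rt
Reagents that add atoms: 4-methoxybenzyl alcohol, COc1ccc(CO)cc1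
Why: phosphine-catalysed conjugate addition of an alcohol to a terminal ynone should give the (E)-β-alkoxy enone, the primary benzylic alcohol in excess outcompeting the hindered secondary hydroxyl.

Step 7
Reactants: 11 (1E,6S,7E)-6-hydroxy-7-iodo-1-[(4-methoxybenzyl)oxy]nona-1,7-dien-3-one
Product: 12 (1E,6S,7E)-7-iodo-1-[(4-methoxybenzyl)oxy]-3-oxonona-1,7-dien-6-yl acetate
Conditions: Ac2O, pyridine, DMAP (cat.), CH2Cl2, 0 °C
Reagents that add atoms: acetic anhydride, CC(=O)OC(C)=O
Why: standard acylation installs the C2 acetate of the target at this point, so that no protecting-group exchange is needed at this oxygen later.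

Step 8
Reactants: 12 (1E,6S,7E)-7-iodo-1-[(4-methoxybenzyl)oxy]-3-oxonona-1,7-dien-6-yl acetate
Product: 13 (1E,3Z,6S,7E)-3-[(tert-butyldimethylsilyl)oxy]-7-iodo-1-[(4-methoxybenzyl)oxy]nona-1,3,7-trien-6-yl acetate
Conditions: TBSOTf, Et3N, Et2O, −78 to 0 °C
Reagents that add atoms: tert-butyldimethylsilyl trifluoromethanesulfonate, CC(C)(C)[Si](C)(C)OS(=O)(=O)C(F)(F)F
Why: soft enolisation of the vinylogous ester at its only enolisable position should give the 1-alkoxy-3-silyloxy diene, the amine/silyl triflate conditions favouring the (3Z) enol ether (silyloxy cis to the chain) that puts the tether "outside" in the s-cis diene.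

Step 9
Reactants: 14 (E)-1,2-bis(tributylstannyl)ethene; 15 acetyl chloride
Product: 16 (E)-4-(tributylstannyl)but-3-en-2-one
Conditions: PdCl2(PPh3)2 (cat.), THF, 50 °C, 14 in excess
Reagents that add atoms: none
Why: Stille acylation (acid chloride plus vinylstannane) proceeds with retention of the E geometry, and the electron-poor product stannane transmetalates more slowly than 14, so monoacylation should prevail.

Step 10
Reactants: 13 (1E,3Z,6S,7E)-3-[(tert-butyldimethylsilyl)oxy]-7-iodo-1-[(4-methoxybenzyl)oxy]nona-1,3,7-trien-6-yl acetate; 16 (E)-4-(tributylstannyl)but-3-en-2-one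
Product: 18 (1Z,2S)-2α-acetoxy-7α-acetyl-4-(tert-butyldimethylsilyloxy)-1-ethylidene-6α-(4-methoxybenzyloxy)-2,3,3aβ,6,7,7aα-hexahydro-1H-indene (trans-fused), via tetraenone 17 (not isolated)
Conditions: Pd2(dba)3 (cat.), AsPh3, CuI (cat.), DMF, 25–40 °C; then toluene, 60 °C
Reagents that add atoms: none
Why: Stille coupling (oxidative addition of zerovalent palladium into the C–I bond of 13, transmetalation from 16, reductive elimination with retention at both alkenes) unveils the (E)-enone of 17, which then undergoes a concerted, asynchronous intramolecular [4+2] cycloaddition in which the silyl enol ether terminus C3a bonds to the enone β-carbon C7a and the alkoxy-bearing terminus C6 bonds to the α-carbon C7; the closest precedents are intramolecular Diels–Alder reactions of 1-alkoxy-3-silyloxy dienes, of 1,3,8-nonatrienes with a terminal ketone, and Stille/Diels–Alder tandems. Ring A (five-membered) closes as the fused tether ring through the C3a–C7a bond, and ring B (six-membered) closes as the cyclohexene of the suprafacial 4π+2π addition through the C3a–C7a and C6–C7 bonds. The (3Z) and (1E) enol ether geometries place C3 and the PMB-oxy group "outside", the (E)-enone places acetyl trans to C1, and the acetyl-endo transition state therefore gives H-3a and H-7a trans with O-6 and the 7-acetyl group cis to each other on the α face. The absolute sense is relayed from C2: allylic 1,3-strain with the Z-methyl of the ethylidene forces C2–H towards the alkene plane and the acetate pseudoaxial, which corresponds to the diastereomer with the 2-acetate syn to H-7a. The step needs endo (trans-fusion) and π-facial selectivity; matched polarity, secondary overlap of the endo acetyl, exo placement of the bulky sp2 tether carbon C1 and the allylic strain element are expected to secure them, and no Lewis acid is used so that the silyloxy diene survives.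

Step 11
Reactants: 18 (the cycloadduct)
Product: 19 (1Z,2S)-2α-acetoxy-4-(tert-butyldimethylsilyloxy)-1-ethylidene-6α-(4-methoxybenzyloxy)-7α-(prop-1-en-2-yl)-2,3,3aβ,6,7,7aα-hexahydro-1H-indene
Conditions: Ph3PCH3Br, KN(SiMe3)2, THF, 0 °C; then 18, −78 to 0 °C
Reagents that add atoms: methyltriphenylphosphonium bromide, C[P+](c1ccccc1)(c1ccccc1)c1ccccc1.[Br-]
Why: Wittig methylenation of the only free ketone (the C4 carbonyl is masked as its silyl enol ether) should convert acetyl into isopropenyl, and C7 already holds the thermodynamically preferred equatorial configuration.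

Step 12
Reactants: 19 (the isopropenyl compound)
Product: 20 (1Z,2S)-2α-acetoxy-4-(tert-butyldimethylsilyloxy)-1-ethylidene-7α-isopropyl-6α-(4-methoxybenzyloxy)-2,3,3aβ,6,7,7aα-hexahydro-1H-indene
Conditions: H2 (1 atm), RhCl(PPh3)3 (cat.), benzene, rt
Reagents that add atoms: none
Why: homogeneous hydrogenation with RhCl(PPh3)3 should reduce the 1,1-disubstituted isopropenyl group selectively over the trisubstituted ethylidene and silyl enol ether double bonds, and it creates no new stereocentre.

Step 13
Reactants: 20 (the isopropyl silyl enol ether)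
Product: 22 (1Z,2S)-2α-acetoxy-1-ethylidene-5β-hydroxy-7α-isopropyl-6α-(4-methoxybenzyloxy)-3aβ,7aα-octahydro-4H-inden-4-one, via silyloxy epoxide 21 (not isolated)
Conditions: DMDO, acetone/CH2Cl2, −78 to −40 °C; then HF·pyridine, THF, 0 °C
Reagents that add atoms: dimethyldioxirane, CC1(C)OO1
Why: Rubottom oxidation, in which the electron-rich silyl enol ether should react far faster than the ethylidene and the oxidant should add to the β face, anti to the pseudoaxial 6α-PMB ether and along the axial trajectory, so that the new C5 oxygen is trans-diaxial to O-6.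

Step 14
Reactants: 22 (the α-hydroxy ketone)
Product: 23 (1Z,2S)-2α-acetoxy-1-ethylidene-7α-isopropyl-6α-(4-methoxybenzyloxy)-4-methylene-3aβ,7aα-octahydro-1H-inden-5β-ol
Conditions: Zn, CH2Br2, TiCl4 (preformed reagent), THF/CH2Cl2, 0 °C to rt
Reagents that add atoms: dibromomethane, BrCBr
Why: Takai–Lombardo methylenation, a non-basic carbonyl olefination that tolerates free hydroxyl, ester and ether groups, should convert the hindered C4 ketone into the exocyclic methylene without epimerising C3a or C5 and without β-elimination of the C6 ether.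

Step 15
Reactants: 24 ethyl pent-2-ynoate
Product: 25 ethyl (Z)-3-methylpent-2-enoate
Conditions: MeLi (2 equiv), CuI, THF, −78 °C; aq. NH4Cl at −78 °C
Reagents that add atoms: methyllithium (used as Me2CuLi), [Li]C
Why: syn-carbocupration of the ynoate followed by protonation with retention at low temperature should place the new methyl and the new hydrogen cis, which is the Z enoate (ethyl cis to the ester).

Step 16
Reactants: 25 ethyl (Z)-3-methylpent-2-enoate
Product: 26 (Z)-3-methylpent-2-enoic acid
Conditions: LiOH, THF/H2O, rt; then aq. HCl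
Reagents that add atoms: lithium hydroxide, [Li+].[OH-]
Why: saponification by acyl substitution does not involve the trisubstituted double bond, so the Z geometry should be kept.

Step 17
Reactants: 23 (the allylic alcohol); 26 (Z)-3-methylpent-2-enoic acid
Product: 27 (1Z,2S)-2α-acetoxy-1-ethylidene-7α-isopropyl-6α-(4-methoxybenzyloxy)-4-methylene-3aβ,7aα-octahydro-1H-inden-5β-yl (Z)-3-methylpent-2-enoate
Conditions: EDC·HCl, DMAP (cat.), CH2Cl2, 0 °C to rt
Reagents that add atoms: none
Why: Steglich-type carbodiimide esterification of the only free hydroxyl (the axial allylic one at C5), run cold and with little DMAP to limit ketene or dienolate formation that would scramble the Z enoate.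

Step 18
Reactants: 27 (the PMB-protected ester)
Product: 28 (1Z,2S,3aR,5S,6S,7S,7aR)-2-acetoxy-1-ethylidene-6-hydroxy-7-isopropyl-4-methyleneoctahydro-1H-inden-5-yl (Z)-3-methylpent-2-enoate (CNP0418642.1)
Conditions: DDQ, CH2Cl2/pH 7 buffer, 0 °C
Reagents that add atoms: none
Why: oxidative cleavage of the PMB ether by DDQ should leave both esters and the three alkenes untouched, and the trans-diaxial arrangement of O-5 and O-6 prevents acyl migration to the freed C6 hydroxyl.

**Compound list**

1 | methyl 4-chloro-4-oxobutanoate | COC(=O)CCC(=O)Cl | starting material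
2 | propyne | CC#C | starting material
3 | methyl 4-oxohept-5-ynoate | COC(=O)CCC(=O)C#CC | intermediate
4 | methyl (S)-4-hydroxyhept-5-ynoate | COC(=O)CC[C@H](O)C#CC | intermediate
5 | (S)-5-(prop-1-yn-1-yl)dihydrofuran-2(3H)-one | O=C1CC[C@@H](C#CC)O1 | intermediate
6 | (S)-4-hydroxy-N-methoxy-N-methylhept-5-ynamide | CON(C)C(=O)CC[C@H](O)C#CC | intermediate
7 | (4S,5E)-4-hydroxy-N-methoxy-N-methyl-5-(tributylstannyl)hept-5-enamide | CON(C)C(=O)CC[C@H](O)/C(=C\C)[Sn](CCCC)(CCCC)CCCC | intermediate
8 | (4S,5E)-4-hydroxy-5-iodo-N-methoxy-N-methylhept-5-enamide | CON(C)C(=O)CC[C@H](O)/C(=C\C)I | intermediate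
9 | ethynylmagnesium bromide | C#C[Mg]Br | starting material
10 | (6S,7E)-6-hydroxy-7-iodonon-7-en-1-yn-3-one | C#CC(=O)CC[C@H](O)/C(=C\C)I | intermediate
11 | (1E,6S,7E)-6-hydroxy-7-iodo-1-[(4-methoxybenzyl)oxy]nona-1,7-dien-3-one | COc1ccc(CO/C=C/C(=O)CC[C@H](O)/C(=C\C)I)cc1 | intermediate
12 | (1E,6S,7E)-7-iodo-1-[(4-methoxybenzyl)oxy]-3-oxonona-1,7-dien-6-yl acetate | COc1ccc(CO/C=C/C(=O)CC[C@H](OC(C)=O)/C(=C\C)I)cc1 | intermediate
13 | (1E,3Z,6S,7E)-3-[(tert-butyldimethylsilyl)oxy]-7-iodo-1-[(4-methoxybenzyl)oxy]nona-1,3,7-trien-6-yl acetate | COc1ccc(CO/C=C/C(O[Si](C)(C)C(C)(C)C)=C/C[C@H](OC(C)=O)/C(=C\C)I)cc1 | intermediate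
14 | (E)-1,2-bis(tributylstannyl)ethene | CCCC[Sn](CCCC)(CCCC)/C=C/[Sn](CCCC)(CCCC)CCCC | starting material
15 | acetyl chloride | CC(=O)Cl | starting material
16 | (E)-4-(tributylstannyl)but-3-en-2-one | CC(=O)/C=C/[Sn](CCCC)(CCCC)CCCC | intermediate
17 | (1E,3Z,6S,7Z,8E)-3-[(tert-butyldimethylsilyl)oxy]-7-ethylidene-1-[(4-methoxybenzyl)oxy]-10-oxoundeca-1,3,8-trien-6-yl acetate | COc1ccc(CO/C=C/C(O[Si](C)(C)C(C)(C)C)=C/C[C@H](OC(C)=O)/C(=C\C)/C=C/C(C)=O)cc1 | intermediate
18 | trans-fused cycloadduct: (1Z,2S)-2α-acetoxy-7α-acetyl-4-(TBS-oxy)-1-ethylidene-6α-(PMB-oxy)-2,3,3aβ,6,7,7aα-hexahydro-1H-indene | CC(C)(C)[Si](C)(C)OC=1[C@@H]2C[C@H](OC(C)=O)/C(=C\C)[C@H]2[C@H](C(C)=O)[C@H](OCc3ccc(OC)cc3)C=1 | intermediate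
19 | 7α-isopropenyl analogue of 18 | CC(C)(C)[Si](C)(C)OC=1[C@@H]2C[C@H](OC(C)=O)/C(=C\C)[C@H]2[C@H](C(C)=C)[C@H](OCc3ccc(OC)cc3)C=1 | intermediate
20 | 7α-isopropyl analogue of 18 | CC(C)(C)[Si](C)(C)OC=1[C@@H]2C[C@H](OC(C)=O)/C(=C\C)[C@H]2[C@H](C(C)C)[C@H](OCc3ccc(OC)cc3)C=1 | intermediate
21 | 4β,5β-epoxide of 20 (4α-TBS-oxy oxirane) | CC(C)(C)[Si](C)(C)O[C@]12[C@@H]3C[C@H](OC(C)=O)/C(=C\C)[C@H]3[C@H](C(C)C)[C@H](OCc4ccc(OC)cc4)[C@H]1O2 | intermediate
22 | (1Z,2S)-2α-acetoxy-1-ethylidene-5β-hydroxy-7α-isopropyl-6α-(PMB-oxy)-3aβ,7aα-octahydro-4H-inden-4-one | O=C1[C@@H]2C[C@H](OC(C)=O)/C(=C\C)[C@H]2[C@H](C(C)C)[C@H](OCc3ccc(OC)cc3)[C@H]1O | intermediate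
23 | (1Z,2S)-2α-acetoxy-1-ethylidene-7α-isopropyl-6α-(PMB-oxy)-4-methylene-3aβ,7aα-octahydro-1H-inden-5β-ol | C=C1[C@@H]2C[C@H](OC(C)=O)/C(=C\C)[C@H]2[C@H](C(C)C)[C@H](OCc3ccc(OC)cc3)[C@H]1O | intermediate
24 | ethyl pent-2-ynoate | CCC#CC(=O)OCC | starting material
25 | ethyl (Z)-3-methylpent-2-enoate | CCOC(=O)/C=C(/C)CC | intermediate
26 | (Z)-3-methylpent-2-enoic acid | OC(=O)/C=C(/C)CC | intermediate
27 | 6-O-PMB ether of the target | C=C1[C@@H]2C[C@H](OC(C)=O)/C(=C\C)[C@H]2[C@H](C(C)C)[C@H](OCc3ccc(OC)cc3)[C@H]1OC(=O)/C=C(/C)CC | intermediate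
28 | (1Z,2S,3aR,5S,6S,7S,7aR)-2-acetoxy-1-ethylidene-6-hydroxy-7-isopropyl-4-methyleneoctahydro-1H-inden-5-yl (Z)-3-methylpent-2-enoate | C=C1[C@@H]2C[C@H](OC(C)=O)/C(=C\C)[C@H]2[C@H](C(C)C)[C@H](O)[C@H]1OC(=O)/C=C(/C)CC | target

**Step count**

Total: 18 steps. Longest linear sequence: 15 steps (steps 1–8, 10–14, 17 and 18).

**Steps most likely to fail, with fallbacks**

Step 10. The thermal cycloaddition may show poor endo/exo discrimination (erosion of the trans ring fusion) or poor π-facial control, and the silyloxy diene may hydrolyse before it reacts. In the fallback the two bonds are made one after the other. Compounds 13 and 16 are coupled as in step 10 but at 0–20 °C, and the crude tetraenone 17 is treated at −78 °C with catalytic TBSOTf and 2,6-di-tert-butylpyridine. An intramolecular Mukaiyama–Michael addition (5-exo) then closes ring A first, through an open transition state that favours the trans-1,2-disubstituted cyclopentane, and transfers the silyl group to the acetyl enolate, giving the monocyclic silyl enol ether F1. A second silyl-triflate-catalysed Mukaiyama–Michael addition of this enol ether to the β-alkoxy enone (chair transition state, acetyl equatorial) closes ring B and regenerates the C4 silyl enol ether. The fallback sets out from 13 and comes back to the route at 18.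

Step 4. The Pd–H addition may lose regiocontrol (tin delivered to the methyl-bearing carbon), or the stannane may be protodestannylated. In the fallback the regiochemistry is taken from carbonyl polarisation instead. Ynone 3 is hydrostannylated (Bu3SnH, PdCl2(PPh3)2 cat.), where hydride goes to the β-carbon, to give the α-stannyl enone F2. Iododestannylation with I2 gives the α-iodo enone F3. CBS reduction with the (R)-oxazaborolidine and catecholborane (iodovinyl as the large group) should then give the (S)-allylic alcohol F4, which is converted directly with MeNH(OMe)·HCl/AlMe3 into the Weinreb amide. The fallback sets out from 3 and comes back at 8.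

Step 17. Activation of the acid may cause Z/E scrambling or deconjugation through a vinylketene or dienolate, and acylation of the hindered axial alcohol may be slow. In the fallback the geometry is created after the ester bond. Alcohol 23 is esterified with pent-2-ynoic acid (DCC, DMAP cat.), which is small and has no geometry to lose, to give the ynoate F5. Syn-carbocupration with Me2CuLi at −78 °C and low-temperature protonation, as in step 15, then gives the Z enoate. The fallback sets out from 23 and comes back at 27.

**Further compounds**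

F1 | step 10 | (S)-acetoxy trans-disubstituted ethylidenecyclopentane carrying the (E)-3-(PMB-oxy)acryloyl group and the (Z)-2-(TBS-oxy)prop-1-enyl group | O=C(/C=C/OCc1ccc(OC)cc1)[C@@H]2C[C@H](OC(C)=O)/C(=C\C)[C@H]2/C=C(/C)O[Si](C)(C)C(C)(C)C
F2 | step 4 | methyl (E)-4-oxo-5-(tributylstannyl)hept-5-enoate | COC(=O)CCC(=O)/C(=C\C)[Sn](CCCC)(CCCC)CCCC
F3 | step 4 | methyl (E)-5-iodo-4-oxohept-5-enoate | COC(=O)CCC(=O)/C(=C\C)I
F4 | step 4 | methyl (4S,5E)-4-hydroxy-5-iodohept-5-enoate | COC(=O)CC[C@H](O)/C(=C\C)I
F5 | step 17 | 5β-pent-2-ynoate of alcohol 23 | C=C1[C@@H]2C[C@H](OC(C)=O)/C(=C\C)[C@H]2[C@H](C(C)C)[C@H](OCc3ccc(OC)cc3)[C@H]1OC(=O)C#CCC
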